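(All constants are assumed; what happens was integrated by code.)

Green is the same charge as ochre in a warmer bath, so reckon ochre first and let green follow.

- ochre: substrate 0.17 M; free catalyst 0.87 mol%; temperature 25 °C; time 20 min
- green: substrate 0.17 M; free catalyst 0.87 mol%; temperature 33 °C; time 20 min

    substrate + free catalyst ⇌ catalyst intermediate A (K1 = 6.49 /M, k1 = 4140 /M/min, Ea1 = 37.0 kJ/mol, ΔH1 = −20.0 kJ/mol)
    catalyst intermediate A → catalyst intermediate B (k2 = 14.6 /min, Ea2 = 76.0 kJ/mol)
    catalyst intermediate B → free catalyst + target (k3 = 14.5 /min, Ea3 = 85.0 kJ/mol)
    substrate + target → side product (k4 = 0.0542 /M/min, Ea4 = 72.0 kJ/mol)
    (constants at 25 °C)

- which of these there is most of at the end, counted by the substrate in it, ochre (side product / target / catalyst intermediate A / substrate / catalyst intermediate B)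
- which of these there is most of at the end, counted by the substrate in it, green (side product / target / catalyst intermediate A / substrate / catalyst intermediate B)
- the largest of these amounts at the end, in percent of the substrate charged, ochre
- the largest of these amounts at the end, in percent of the substrate charged, green

- percentages count the substrate that a species holds: one side product counts as two
- all constants are for 25 °C and move with temperature by the activation energies and enthalpies

Write x for the fraction of the substrate charge still free. Catalyst intermediate A falls back 43.7 times faster than it goes on, so you may treat binding as balanced. Then A stands to free catalyst as S times x, where S is the **saturation number**, the equilibrium constant of binding times the starting substrate: 1.10. With S this close to unity, the rate has no whole order in substrate, and it drifts towards pseudo-first-order as x falls.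

Steps 2 and 3 run at 14.6 /min and 14.5 /min, so neither is the rate-limiting step, and intermediate B stands about level with A. That gives a weight for the bound forms, 2.01, and a clock, step 2 times the catalyst loading, 0.127 /min.

Is S enough? No: it gives the shape and no minutes. Integrating the rate, the time to reach x is the sum of two pieces divided by the clock: the logarithm of charge over what is left, divided by S, and the weight times the fraction gone.

| Fraction left | Time needed, ochre |
|---|---|
| 50.0% | 12.9 min |
| 33.3% | 18.4 min |
| 25.0% | 21.8 min |

So at 20 min I expect ochre to hold between 33.3% and 25.0% of its substrate. With x and target both at 0.5, the cycle runs 14.4 times faster than step 4, so I expect target on top. My reckoning stops there and gives no figure for green, where I expect more conversion and target on top again.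

The forecast says 65% for ochre and 87% for green, and that “target is the largest pool in both runs”.

The flasks give target at 66.0% in ochre and 86.9% in green, the largest amount in both, so the forecast stands. Ochre keeps 27% of its substrate, inside my range. Put that into the saturation number: A over free catalyst should be 0.297, and ochre's catalyst reads 0.292.

Now read ochre at 30 min. The same sum reaches x of 10.0% at 30.7 min, which puts A over free catalyst near 0.110. The computed flask holds 9.3% substrate, and its ratio is 0.100.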